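**Retrosynthetic overview**
1. The ten-membered carbocycle is closed last, by ring-closing metathesis at C1=C10, after all four esters and both ring oxiranes are in place.
2. Both ring oxiranes are cut at C–O and relayed through one hydroxyl: the 2,3-oxirane comes from an anti chlorohydrin (C3–O displaces C2–Cl), the 4,5-oxirane from a C3–OH-directed epoxidation of the (Z)-C4=C5 alkene.
3. The chlorohydrin and its vinyl handle come from an enantioselective anti-chloroallylboration of a (Z)-enal; the 8,9-syn-diol and the C10 methylidene come from a Brown alkoxyallylboration of a butenolide aldehyde.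
4. The butenolide is the first ring: its lactone C–O bond closes when an alkenylmagnesium chelate, made by anti-carbomagnesiation of a propargylic alcohol, is carboxylated; C6 is set by asymmetric alkynylation.
5. Ring order: butenolide, then the side-chain oxirane (brought in as its acid), then the 4,5-oxirane, then the 2,3-oxirane, then the ten-membered ring.

Assumption: germacranolide numbering is used (lactone C12–O–C6, C7=C11, C13 = CH2OAc, C14 = CH2O on C10, C15 = CH3 on C4); the target is read as (2R,3S,4S,5S,6R,8R,9R,2′S) with a 1(10)Z alkene.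

**Step 1**
Reactants: 1 prop-2-yn-1-ol
Product: 3 (2Z)-3-iodo-2-methylprop-2-en-1-ol, via magnesium chelate 2 (not isolated)
Conditions: MeMgBr (2.5 equiv), CuI (10 mol%), THF, −10 °C to rt; then I2, −60 °C to rt
Reagents that add atoms: methylmagnesium bromide C[Mg]Br; iodine II
Why: Duboudin anti-carbomagnesiation puts methyl on the alkyne carbon next to the alkoxide and holds the alkenyl–Mg bond cis to CH2O in a chelate, so iodinolysis with retention fixes the Z geometry of the future C4=C5 alkene.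

**Step 2**
Reactants: 3 (2Z)-3-iodo-2-methylprop-2-en-1-ol
Product: 4 TBDPS ether of 3
Conditions: TBDPSCl, imidazole, CH2Cl2, 0 °C to rt
Reagents that add atoms: tert-butyl(chloro)diphenylsilane CC(C)(C)[Si](Cl)(c1ccccc1)c1ccccc1
Why: Standard silylation of a primary alcohol gives a robust ether that masks the C3 oxygen until step 16.

**Step 3**
Reactants: 4 TBDPS ether of 3
Product: 6 (2Z)-4-[tert-butyl(diphenyl)silyloxy]-3-methylbut-2-enal, via vinyllithium 5 (not isolated)
Conditions: tBuLi (2.1 equiv), Et2O, −78 °C; DMF, −78 °C; aq NH4Cl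
Reagents that add atoms: N,N-dimethylformamide CN(C)C=O
Why: Iodine–lithium exchange proceeds with retention of alkene geometry and Bouveault formylation with DMF then gives the Z-enal.

**Step 4**
Reactants: 6 (2Z)-4-[tert-butyl(diphenyl)silyloxy]-3-methylbut-2-enal; 7 tert-butyl(dimethyl)(prop-2-yn-1-yloxy)silane
Product: 8 (2Z,4S)-7-[tert-butyl(dimethyl)silyloxy]-1-[tert-butyl(diphenyl)silyloxy]-2-methylhept-2-en-5-yn-4-ol
Conditions: Me2Zn (3 equiv), (R,R)-ProPhenol [2,6-bis{[(2R)-2-(hydroxydiphenylmethyl)pyrrolidin-1-yl]methyl}-4-methylphenol] (20 mol%), Ph3P=O (40 mol%), toluene, 0 °C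
Reagents that add atoms: none
Why: Trost zinc–ProPhenol asymmetric alkynylation of the enal must deliver the alkynyl group to the Re face to set the carbinol (4S here, the future C6); the (R,R) ligand is chosen from memory of its usual sense, and the antipode is used if it proves opposite.

**Step 5**
Reactants: 8 propargylic alcohol (2Z,4S)
Product: 11 (5S)-3-(TBSO-methyl)-4-[(isopropoxydimethylsilyl)methyl]-5-[(1Z)-3-(TBDPSO)-2-methylprop-1-enyl]furan-2(5H)-one, via alkenylmagnesium chelate 9 (not isolated), via hydroxy acid 10 (not isolated)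
Conditions: (iPrO)Me2SiCH2MgCl (3.5 equiv), CuI (15 mol%), THF, 0 to 45 °C; CO2 (1 atm), 0 °C to rt; aq citric acid
Reagents that add atoms: (isopropoxydimethylsilyl)methylmagnesium chloride CC(C)O[Si](C)(C)C[Mg]Cl; carbon dioxide O=C=O
Why: Alkoxide-directed anti-carbomagnesiation (Duboudin/Fallis) puts the silylmethyl group on C7 and the chelated alkenyl–Mg bond on C11 cis to the C6 oxygen, so carboxylation and acidification lactonise directly to the tetrasubstituted butenolide with C6 untouched.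

**Step 6**
Reactants: 11 silylmethyl butenolide
Product: 12 (5S)-4-(hydroxymethyl) butenolide (otherwise as 11)
Conditions: H2O2 (30%), KF, KHCO3, THF/MeOH, rt
Reagents that add atoms: hydrogen peroxide OO
Why: Tamao–Fleming oxidation converts the C–Si bond of the alkoxysilane into C–OH and unmasks the C8 hydroxymethyl group.

**Step 7**
Reactants: 12 hydroxymethyl butenolide
Product: 13 (2S)-4-(TBSO-methyl)-2-[(1Z)-3-(TBDPSO)-2-methylprop-1-enyl]-5-oxo-2,5-dihydrofuran-3-carbaldehyde
Conditions: Dess–Martin periodinane, NaHCO3, CH2Cl2, 0 °C to rt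
Reagents that add atoms: none
Why: Dess–Martin oxidation of the primary allylic alcohol gives the non-enolisable C8 aldehyde under buffered, base-free conditions.

**Step 8**
Reactants: 14 2-methylidenepropane-1,3-diol
Product: 15 3-(methoxymethoxy)-2-[(methoxymethoxy)methyl]prop-1-ene
Conditions: MOMCl, iPr2NEt, CH2Cl2, 0 °C to rt
Reagents that add atoms: chloromethyl methyl ether COCCl
Why: O-alkylation of both hydroxyls (Williamson type) gives the symmetrical bis-acetal, so either allylic CH2 gives the same anion on lithiation.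

**Step 9**
Reactants: 13 butenolide aldehyde; 15 bis-MOM allyl ether
Product: 18 (5S)-butenolide bearing at C7 the (8R,9R)-8-hydroxy-9-(methoxymethoxy)-10-methylidene-14-(methoxymethoxy) chain, via allyllithium 16 (not isolated), via allylborane 17 (not isolated)
Conditions: 15, sBuLi, THF, −78 °C; (−)-Ipc2BOMe [from (+)-α-pinene], −78 °C; BF3·OEt2; 13, −78 °C; HOCH2CH2NH2, rt
Reagents that add atoms: none
Why: Brown alkoxyallylboration with the γ-alkoxyallylborane (alkoxy cis to CH2B) goes through a chair Zimmerman–Traxler transition state to the syn 8,9-diol derivative, and the Ipc groups from (+)-α-pinene direct attack to the Si face of the aldehyde, setting 8R and 9R.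

**Step 10**
Reactants: 18 alkoxyallylation adduct
Product: 20 (6S,8R,9R)-8,13-diacetate (9,14-bis-MOM ether; 3-O-TBDPS), via diol 19 (not isolated)
Conditions: camphorsulfonic acid (10 mol%), MeOH/CH2Cl2, 0 °C; concentrate; Ac2O, pyridine, 4-dimethylaminopyridine (cat.), CH2Cl2, 0 °C to rt
Reagents that add atoms: acetic anhydride CC(=O)OC(C)=O
Why: Acid-catalysed methanolysis removes only the primary TBS ether (TBDPS and MOM survive) and one nucleophile-catalysed acetylation then installs both acetates of the target.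

**Step 11**
Reactants: 20 diacetate bis-MOM ether
Product: 21 (6S,8R,9R)-9,14-diol (8,13-diacetate; 3-O-TBDPS)
Conditions: Me2BBr, CH2Cl2, −78 °C; then THF/aq NaHCO3
Reagents that add atoms: none
Why: Guindon acetal cleavage with Me2BBr removes both MOM groups at low temperature without touching the acetates, the silyl ether or the alkenes.

**Step 12**
Reactants: 21 9,14-diol; 22 3-methylbut-2-enoyl chloride
Product: 23 (6S,8R,9R)-14-O-(3-methylbut-2-enoyl) 9-alcohol
Conditions: 2,4,6-collidine, CH2Cl2, −78 to −30 °C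
Reagents that add atoms: none
Why: Chemoselective acylation with the acid chloride takes the primary allylic C14 hydroxyl in preference to the hindered secondary C9 hydroxyl at low temperature.

**Step 13**
Reactants: 24 2-methylprop-2-en-1-ol
Product: 25 [(2R)-2-methyloxiran-2-yl]methanol
Conditions: Ti(OiPr)4 (5 mol%), D-(−)-diisopropyl tartrate (6 mol%), tBuOOH, 4 Å MS, CH2Cl2, −20 °C
Reagents that add atoms: tert-butyl hydroperoxide CC(C)(C)OO
Why: Sharpless catalytic asymmetric epoxidation of the 2-substituted allylic alcohol with the D-tartrate gives the (R)-epoxy alcohol under reagent control.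

**Step 14**
Reactants: 25 (R)-2-methylglycidol
Product: 26 (2S)-2-methyloxirane-2-carboxylic acid
Conditions: RuCl3 hydrate (2 mol%), NaIO4, MeCN/EtOAc/H2O, 0 °C to rt
Reagents that add atoms: water O
Why: Ruthenium tetroxide-catalysed oxidation (Sharpless conditions) takes the primary alcohol to the acid without opening the oxirane; the stereocentre is untouched and its descriptor changes only through priority.

**Step 15**
Reactants: 23 9-alcohol; 26 (S)-2-methylglycidic acid
Product: 27 (6S,8R,9R,2′S)-9-O-(2-methyloxirane-2-carbonyl) ester (3-O-TBDPS)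
Conditions: 26, 2,4,6-Cl3C6H2COCl, Et3N, THF, 0 °C; then 23, 4-dimethylaminopyridine, toluene, rt
Reagents that add atoms: none
Why: Yamaguchi esterification through the mixed anhydride acylates the hindered secondary allylic C9 hydroxyl with retention and leaves the acid's oxirane intact.

**Step 16**
Reactants: 27 fully esterified TBDPS ether
Product: 29 (6S,8R,9R,2′S)-(4Z)-enal with C3 as CHO, via allylic alcohol 28 (not isolated)
Conditions: HF·pyridine, pyridine, THF, 0 °C to rt; aq NaHCO3; crude, MnO2, CH2Cl2, rt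
Reagents that add atoms: none
Why: Fluoride desilylation followed by chemoselective MnO2 oxidation of the only allylic alcohol gives the Z-enal without Z/E isomerisation.

**Step 17**
Reactants: 30 (1E)-1,3-dichloroprop-1-ene
Product: 31 2-[(2E)-3-chloroprop-2-en-1-yl]-4,4,5,5-tetramethyl-1,3,2-dioxaborolane
Conditions: B2pin2, Pd2(dba)3 (1.5 mol%), DMSO, 50 °C
Reagents that add atoms: bis(pinacolato)diboron CC1(C)OB(OC1(C)C)B1OC(C)(C)C(C)(C)O1
Why: Palladium-catalysed Miyaura-type allylic borylation goes through the 1-chloro-π-allyl complex, which is borylated at the unsubstituted terminus while the E vinyl chloride is kept.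

**Step 18**
Reactants: 29 (4Z)-enal; 31 (E)-3-chloroallyl pinacol boronate
Product: 32 (2S,3R,6S,8R,9R,2′S)-anti-chlorohydrin with C3–OH and C2–Cl and a C1 vinyl group
Conditions: (S)-TRIP [(S)-3,3′-bis(2,4,6-triisopropylphenyl)-1,1′-binaphthyl-2,2′-diyl hydrogen phosphate] (5 mol%), 4 Å MS, toluene, −30 °C; aq NaHCO3
Reagents that add atoms: none
Why: Proposed new method: chiral phosphoric acid-catalysed anti-chloroallylboration, in which the acid hydrogen-bonds to a boronate oxygen while its phosphoryl oxygen holds the formyl hydrogen, the E-γ-chloroallyl boronate reacts through a closed chair transition state with chlorine equatorial to give the 2,3-anti chlorohydrin, and the (S)-acid exposes the Si face of the enal to set C3 (R here, the future 3S) and C2 (S here, inverted in step 19); the closest known reactions are the phosphoric acid-catalysed allyl- and crotylboration of aldehydes with pinacol boronates (Antilla) and the stoichiometric chloroallylboration with (Z)-γ-chloroallyl-B(Ipc)2, which gives only syn chlorohydrins.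

**Step 19**
Reactants: 32 anti-chlorohydrin
Product: 34 (2R,3S,4S,5S,6R,8R,9R,2′S)-bis-oxirane diene with C1 vinyl and C10 methylidene, via epoxy chlorohydrin 33 (not isolated)
Conditions: mCPBA (1.2 equiv), NaHCO3, CH2Cl2, 0 °C; aq Na2S2O3 wash; DBU (2 equiv), CH2Cl2, 0 °C
Reagents that add atoms: 3-chloroperbenzoic acid OOC(=O)c1cccc(Cl)c1
Why: Henbest hydroxyl-directed epoxidation of the (Z)-allylic alcohol through its A(1,3)-minimised conformer delivers oxygen syn to C3–OH and gives the threo 4,5-oxirane (4S,5S in the product), and the same C3 oxygen then displaces the anti allylic chloride at C2 with inversion (halohydrin closure, an intramolecular Williamson etherification) to form the trans 2,3-oxirane.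

**Step 20**
Reactants: 34 bis-oxirane diene
Product: 35 target, (2R,3S,4S,5S,6R,8R,9R)-8,13-diacetoxy-2,3:4,5-diepoxy-9-{[(2S)-2-methyloxiran-2-yl]carbonyloxy}-14-[(3-methylbut-2-enoyl)oxy]germacra-1(10)Z,7(11)-dien-12,6-olide
Conditions: second-generation Hoveyda–Grubbs catalyst [RuCl2(H2IMes)(=CH–C6H4-2-OiPr)] (15 mol%), 1,4-benzoquinone (30 mol%), toluene (0.5 mM), 80 °C
Reagents that add atoms: none
Why: Ring-closing metathesis between the vinyl oxirane and the 1,1-disubstituted alkene releases ethene and forms the ten-membered ring, whose strain allows only the ring-cis (1(10)Z) trisubstituted alkene.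

**Compound list**
1 | prop-2-yn-1-ol | C#CCO | starting material
2 | chelated (Z)-alkenylmagnesium alkoxide (4-methyl-2,5-dihydro-1,2-oxamagnesole) | CC1=C[Mg]OC1 | intermediate
3 | (2Z)-3-iodo-2-methylprop-2-en-1-ol | OC/C(C)=C\I | intermediate
4 | tert-butyl{[(2Z)-3-iodo-2-methylprop-2-en-1-yl]oxy}diphenylsilane | CC(C)(C)[Si](c1ccccc1)(c1ccccc1)OC/C(C)=C\I | intermediate
5 | (1Z)-3-[tert-butyl(diphenyl)silyloxy]-2-methylprop-1-en-1-yllithium | CC(C)(C)[Si](c1ccccc1)(c1ccccc1)OC/C(C)=C\[Li] | intermediate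
6 | (2Z)-4-[tert-butyl(diphenyl)silyloxy]-3-methylbut-2-enal | CC(C)(C)[Si](c1ccccc1)(c1ccccc1)OC/C(C)=C\C=O | intermediate
7 | tert-butyl(dimethyl)(prop-2-yn-1-yloxy)silane | C#CCO[Si](C)(C)C(C)(C)C | starting material
8 | (2Z,4S)-7-[tert-butyl(dimethyl)silyloxy]-1-[tert-butyl(diphenyl)silyloxy]-2-methylhept-2-en-5-yn-4-ol | CC(C)(C)[Si](c1ccccc1)(c1ccccc1)OC/C(C)=C\[C@@H](C#CCO[Si](C)(C)C(C)(C)C)O | intermediate
9 | five-membered chelate: C6 alkoxide bound to the C11 alkenylmagnesium, silylmethyl on C7, CH2OTBS on C11 | CC(C)(C)[Si](c1ccccc1)(c1ccccc1)OC/C(C)=C\[C@@H]1O[Mg]C(CO[Si](C)(C)C(C)(C)C)=C1C[Si](C)(C)OC(C)C | intermediate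
10 | (E)-γ-hydroxy acid: C12 acid on C11 cis to the C6 carbinol (C6 configured as in 8) | CC(C)(C)[Si](c1ccccc1)(c1ccccc1)OC/C(C)=C\[C@H](O)/C(C[Si](C)(C)OC(C)C)=C(/CO[Si](C)(C)C(C)(C)C)C(O)=O | intermediate
11 | (5S)-3-{[tert-butyl(dimethyl)silyloxy]methyl}-5-{(1Z)-3-[tert-butyl(diphenyl)silyloxy]-2-methylprop-1-en-1-yl}-4-{[dimethyl(propan-2-yloxy)silyl]methyl}furan-2(5H)-one | CC(C)(C)[Si](c1ccccc1)(c1ccccc1)OC/C(C)=C\[C@@H]1OC(=O)C(CO[Si](C)(C)C(C)(C)C)=C1C[Si](C)(C)OC(C)C | intermediate
12 | (5S)-4-(hydroxymethyl) analogue of 11 | CC(C)(C)[Si](c1ccccc1)(c1ccccc1)OC/C(C)=C\[C@@H]1OC(=O)C(CO[Si](C)(C)C(C)(C)C)=C1CO | intermediate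
13 | (2S)-4-{[tert-butyl(dimethyl)silyloxy]methyl}-2-{(1Z)-3-[tert-butyl(diphenyl)silyloxy]-2-methylprop-1-en-1-yl}-5-oxo-2,5-dihydrofuran-3-carbaldehyde | CC(C)(C)[Si](c1ccccc1)(c1ccccc1)OC/C(C)=C\[C@@H]1OC(=O)C(CO[Si](C)(C)C(C)(C)C)=C1C=O | intermediate
14 | 2-methylidenepropane-1,3-diol | C=C(CO)CO | starting material
15 | 3-(methoxymethoxy)-2-[(methoxymethoxy)methyl]prop-1-ene | C=C(COCOC)COCOC | intermediate
16 | 3-(methoxymethoxy)-2-[(methoxymethoxy)methyl]allyllithium (alkoxy cis to CH2Li) | COCO/C=C(\C[Li])COCOC | intermediate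
17 | B-{3-(methoxymethoxy)-2-[(methoxymethoxy)methyl]allyl}bis(isopinocampheyl)borane (alkoxy cis to CH2B; Ipc from (+)-α-pinene) | COCO/C=C(\CB([C@@H]1C[C@@H]2C[C@H]([C@H]1C)C2(C)C)[C@@H]1C[C@@H]2C[C@H]([C@H]1C)C2(C)C)COCOC | intermediate
18 | (5S)-3-{[tert-butyl(dimethyl)silyloxy]methyl}-5-{(1Z)-3-[tert-butyl(diphenyl)silyloxy]-2-methylprop-1-en-1-yl}-4-{(1R,2R)-1-hydroxy-2-(methoxymethoxy)-3-[(methoxymethoxy)methyl]but-3-en-1-yl}furan-2(5H)-one | CC(C)(C)[Si](c1ccccc1)(c1ccccc1)OC/C(C)=C\[C@@H]1OC(=O)C(CO[Si](C)(C)C(C)(C)C)=C1[C@@H](O)[C@H](OCOC)C(=C)COCOC | intermediate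
19 | 3-(hydroxymethyl) analogue of 18 (8,13-diol) | CC(C)(C)[Si](c1ccccc1)(c1ccccc1)OC/C(C)=C\[C@@H]1OC(=O)C(CO)=C1[C@@H](O)[C@H](OCOC)C(=C)COCOC | intermediate
20 | (5S)-3-(acetoxymethyl)-4-{(1R,2R)-1-acetoxy-2-(methoxymethoxy)-3-[(methoxymethoxy)methyl]but-3-en-1-yl}-5-{(1Z)-3-[tert-butyl(diphenyl)silyloxy]-2-methylprop-1-en-1-yl}furan-2(5H)-one | CC(C)(C)[Si](c1ccccc1)(c1ccccc1)OC/C(C)=C\[C@@H]1OC(=O)C(COC(C)=O)=C1[C@@H](OC(C)=O)[C@H](OCOC)C(=C)COCOC | intermediate
21 | (5S)-3-(acetoxymethyl)-4-[(1R,2R)-1-acetoxy-2-hydroxy-3-(hydroxymethyl)but-3-en-1-yl] analogue of 20 | CC(C)(C)[Si](c1ccccc1)(c1ccccc1)OC/C(C)=C\[C@@H]1OC(=O)C(COC(C)=O)=C1[C@@H](OC(C)=O)[C@H](O)C(=C)CO | intermediate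
22 | 3-methylbut-2-enoyl chloride | CC(C)=CC(Cl)=O | starting material
23 | 14-O-(3-methylbut-2-enoyl) derivative of 21 (9-OH free) | CC(C)(C)[Si](c1ccccc1)(c1ccccc1)OC/C(C)=C\[C@@H]1OC(=O)C(COC(C)=O)=C1[C@@H](OC(C)=O)[C@H](O)C(=C)COC(=O)C=C(C)C | intermediate
24 | 2-methylprop-2-en-1-ol | C=C(C)CO | starting material
25 | [(2R)-2-methyloxiran-2-yl]methanol | OC[C@]1(C)CO1 | intermediate
26 | (2S)-2-methyloxirane-2-carboxylic acid | OC(=O)[C@]1(C)CO1 | intermediate
27 | 9-O-[(2S)-2-methyloxirane-2-carbonyl] derivative of 23 (6S,8R,9R) | CC(C)(C)[Si](c1ccccc1)(c1ccccc1)OC/C(C)=C\[C@@H]1OC(=O)C(COC(C)=O)=C1[C@@H](OC(C)=O)[C@H](OC(=O)[C@]2(C)CO2)C(=C)COC(=O)C=C(C)C | intermediate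
28 | C3 primary allylic alcohol from 27 (4Z; 6S,8R,9R,2′S) | OC/C(C)=C\[C@@H]1OC(=O)C(COC(C)=O)=C1[C@@H](OC(C)=O)[C@H](OC(=O)[C@]2(C)CO2)C(=C)COC(=O)C=C(C)C | intermediate
29 | C3 (4Z)-enal (6S,8R,9R,2′S) | O=C/C(C)=C\[C@@H]1OC(=O)C(COC(C)=O)=C1[C@@H](OC(C)=O)[C@H](OC(=O)[C@]2(C)CO2)C(=C)COC(=O)C=C(C)C | intermediate
30 | (1E)-1,3-dichloroprop-1-ene | Cl/C=C/CCl | starting material
31 | 2-[(2E)-3-chloroprop-2-en-1-yl]-4,4,5,5-tetramethyl-1,3,2-dioxaborolane | Cl/C=C/CB1OC(C)(C)C(C)(C)O1 | intermediate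
32 | anti-chlorohydrin: butenolide C6 bears the (1Z,3R,4S)-4-chloro-3-hydroxy-2-methylhexa-1,5-dien-1-yl arm (2S,3R,6S,8R,9R,2′S) | C=C[C@H](Cl)[C@H](O)/C(C)=C\[C@@H]1OC(=O)C(COC(C)=O)=C1[C@@H](OC(C)=O)[C@H](OC(=O)[C@]2(C)CO2)C(=C)COC(=O)C=C(C)C | intermediate
33 | epoxy chlorohydrin: 4,5-oxirane as in 35, (2S,3R)-chlorohydrin, C1 vinyl | C=C[C@H](Cl)[C@H](O)[C@@]2(C)O[C@H]2[C@@H]1OC(=O)C(COC(C)=O)=C1[C@@H](OC(C)=O)[C@H](OC(=O)[C@]2(C)CO2)C(=C)COC(=O)C=C(C)C | intermediate
34 | (2R,3S,4S,5S,6R,8R,9R,2′S)-bis-oxirane with C1 vinyl and C10 methylidene (seco-1,10 form of 35) | C=C[C@H]2O[C@@H]2[C@@]2(C)O[C@H]2[C@@H]1OC(=O)C(COC(C)=O)=C1[C@@H](OC(C)=O)[C@H](OC(=O)[C@]2(C)CO2)C(=C)COC(=O)C=C(C)C | intermediate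
35 | (2R,3S,4S,5S,6R,8R,9R)-8,13-diacetoxy-2,3:4,5-diepoxy-9-{[(2S)-2-methyloxiran-2-yl]carbonyloxy}-14-[(3-methylbut-2-enoyl)oxy]germacra-1(10)Z,7(11)-dien-12,6-olide | CC(=O)OCC1=C2[C@@H](OC(C)=O)[C@H](OC(=O)[C@]3(C)CO3)/C(COC(=O)C=C(C)C)=C\[C@H]3O[C@@H]3[C@@]3(C)O[C@H]3[C@@H]2OC1=O | target

**Totals**
Total step count: 20. Longest linear sequence: 16 (steps 1–7, 9–12, 15, 16, 18–20, from prop-2-yn-1-ol).

**Three steps most likely to fail**

Step 18 (the new chloroallylboration; the reagent and catalyst class are untested on a chlorinated boronate and on this enal). The fallback uses known chemistry only; it sets out from allylic alcohol 28, which is then isolated after the desilylation of step 16 instead of being oxidised, and comes back at 34. Sharpless asymmetric epoxidation of 28 (Ti(OiPr)4, D-(−)-diisopropyl tartrate, tBuOOH, −20 °C; the primary C3 hydroxyl directs, reagent control) gives the 4,5-epoxy alcohol F1. Dess–Martin oxidation gives the epoxy aldehyde F2. Aggarwal sulfur-ylide epoxidation of F2 with the allylsulfonium salt of isothiocineole (the enantiomer that gives the 2R,3S oxirane, mild base) forms the trans vinyl oxirane and so gives 34, bypassing 29, 32 and 33.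

Step 20 (a trisubstituted alkene in a ten-membered ring from a vinyl oxirane and a hindered 1,1-disubstituted alkene). The fallback sets out from chlorohydrin 32 and comes back at target 35; it closes the ring before the oxiranes exist. Ring-closing metathesis of 32 with the same ruthenium catalyst, where the terminal alkene is a plain vinyl group next to a free hydroxyl, gives the macrocyclic chlorohydrin F3. mCPBA epoxidation directed by the C3 hydroxyl gives the macrocyclic epoxy chlorohydrin F4. DBU closes the 2,3-oxirane to give 35.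

Step 6 (the silane is γ to the lactone carbonyl, so fluoride may cause protodesilylation through the dienolate instead of oxidation). The fallback sets out from propargylic alcohol 8 and comes back at 12. The carbomagnesiation of step 5 is quenched with I2 instead of CO2 to give the hydroxy vinyl iodide F5. Tamao–Fleming oxidation at this stage, on a plain allylsilane with no carbonyl to stabilise a carbanion, gives the iodo diol F6. Carbonylative lactonisation (Pd(PPh3)4, CO, Et3N, THF, 50 °C) closes the butenolide onto the cis C6 hydroxyl, the C8 hydroxyl being trans to the acyl group, and gives 12.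

**Further compounds**
F1 | step 18 | 4,5-epoxy alcohol: C3 as CH2OH, (4R,5S)-oxirane, 6R, rest as 28 | OC[C@@]2(C)O[C@H]2[C@@H]1OC(=O)C(COC(C)=O)=C1[C@@H](OC(C)=O)[C@H](OC(=O)[C@]2(C)CO2)C(=C)COC(=O)C=C(C)C
F2 | step 18 | epoxy aldehyde: C3 as CHO on the (4S,5S)-oxirane, 6R, rest as 28 | O=C[C@@]2(C)O[C@H]2[C@@H]1OC(=O)C(COC(C)=O)=C1[C@@H](OC(C)=O)[C@H](OC(=O)[C@]2(C)CO2)C(=C)COC(=O)C=C(C)C
F3 | step 20 | macrocyclic chlorohydrin: 1(10)Z,4Z-diene, (2S,3R)-2-chloro-3-hydroxy, esters as in 35 | CC(=O)OCC1=C2[C@@H](OC(C)=O)[C@H](OC(=O)[C@]3(C)CO3)/C(COC(=O)C=C(C)C)=C\[C@H](Cl)[C@H](O)/C(C)=C\[C@@H]2OC1=O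
F4 | step 20 | macrocyclic epoxy chlorohydrin: 4,5-oxirane as in 35, (2S,3R)-2-chloro-3-hydroxy | CC(=O)OCC1=C2[C@@H](OC(C)=O)[C@H](OC(=O)[C@]3(C)CO3)/C(COC(=O)C=C(C)C)=C\[C@H](Cl)[C@H](O)[C@@]3(C)O[C@H]3[C@@H]2OC1=O
F5 | step 6 | hydroxy vinyl iodide: C11 iodide cis to the C6 carbinol, silylmethyl on C7 | CC(C)(C)[Si](c1ccccc1)(c1ccccc1)OC/C(C)=C\[C@H](O)/C(C[Si](C)(C)OC(C)C)=C(/CO[Si](C)(C)C(C)(C)C)I
F6 | step 6 | iodo diol: C8 as CH2OH, C11 iodide cis to the C6 carbinol | CC(C)(C)[Si](c1ccccc1)(c1ccccc1)OC/C(C)=C\[C@H](O)/C(CO)=C(/CO[Si](C)(C)C(C)(C)C)I
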